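A stirred vessel of constant volume takes the same charges in each flask below, and the flasks differ in the order of entry.

in all of them: free catalyst 4.0 mM; second catalyst 40 µM; time 4.0 min

|  | substrate | coupling partner | remark |
|---|---|---|---|
| zeta | 0.020 M | 0.0200 M (fed, over 3.0 min) | all else is in the flask from the start; the feed brings no volume worth counting |
| theta | 0.020 M | 0.0200 M | everything together at the start |
| alpha | 0.020 M (in portions, 5, over 3.0 min) | 0.0200 M | first portion at the start, last at 3.0 min |
| epsilon | 0.020 M (fed, over 3.0 min) | 0.0200 M | all else is in the flask from the start; the feed brings no volume worth counting |

    coupling partner + second catalyst + intermediate → second catalyst + target (k1 = 2.64 × 10⁵ L² mol⁻² s⁻¹)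
    2 coupling partner → homo dimer (k2 = 2.05 L mol⁻¹ s⁻¹)
    substrate + free catalyst → free catalyst + intermediate (k3 = 13.2 L mol⁻¹ s⁻¹)
    target → over-reaction product (k4 = 0.0881 s⁻¹)

- a step written with two of one species runs at k times the square of its concentration and takes two of it each time
- run time (zeta): 4.0 min

- the flask that comes out highest in amount of over-reaction product, in percent of the substrate charged; "all alike" if 1.5 percentage points covers them all (zeta / theta / alpha / epsilon / all alike)
- amount of over-reaction product at the end, in percent of the substrate charged, zeta
- amount of over-reaction product at the end, in percent of the substrate charged, theta
- amount of over-reaction product at the end, in percent of the substrate charged, alpha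
- amount of over-reaction product at the end, in percent of the substrate charged, epsilon

Two chemists dispute this. The first looks at the half-lives in theta: substrate 0.22 min, intermediate 0.055 min, target 0.13 min, each far shorter than the run of 4.0 min. She concludes that the order of entry washes out and expects one figure within the margin. The second counts the exits open to the coupling partner, and hers is the forecast: zeta highest, with 91% for zeta, 54% for theta, 25% for alpha and 22% for epsilon, each flask's figure being “its coupling yield, which is set by how much partner escapes into homo dimer”.

My own reckoning tests her view on the feeds. Let r be a feed's rate, charge over dosing time, here 6.67 mM min⁻¹, and let k be the constant of the dimer step. The crossing level B× = √(r/(2k)) is the partner concentration at which the dimer step removes partner as fast as the feed delivers material, here 5.21 mM. In epsilon the partner starts at 3.84 times B×, and there the dimer step takes 98.4 mM min⁻¹, more than the intermediate can claim. So I allow coupling about B× of partner in epsilon, which gives 26.0%, above the forecast's 22%. In zeta, early in the feed, the intermediate stands near its charge and the partner holds a quasi-steady level near 0.526 mM, well below B×. The dimer loss in zeta is then about 1.02% of the feed. My reckoning stops there and gives no figure for theta or alpha.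

The simulation gives zeta highest, at 91.0%, then theta at 51.7%, alpha at 26.8% and epsilon at 21.3%. That spread of 70 percentage points goes to the second chemist.

Removing the dimer step cuts the gap between zeta and epsilon from 70 points to 2.5 points, the largest single effect. Even in that run the gap stands above the margin of 1.5 points, so the first chemist's single figure does not hold there. Epsilon's over-reaction product amounts to 4.25 mM, or 0.817 of B×. The neighbour with 0.034 M of substrate has B× at 6.79 mM, so the same fraction predicts 16.3%, and that neighbour gives 14.8%.

(The constants are assumed; the flask was simulated.)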